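The numbers in the tables stem from a simulated flask with constants of no real substance.

The west run, with 5 mM of J on 10 mM of E, reads at most 7% of G, and the south-west run, with 20 mM of J on the same E, reads 25%.

| flask | E | J | remark | time |
|---|---|---|---|---|
| west | 10 mM | 5 mM | run made earlier |  |
| south-west | 10 mM | 20 mM | run made earlier |  |
| south | 15 mM | 10 mM | run made earlier |  |
| flask | 10 mM | 10.0 mM |  | 3.0 min |

| run | time / min | G / % | E / % |
|---|---|---|---|
| west | 0.333 | 0 | 60 |
| west | 0.500 | 5 | 52 |
| west | 0.667 | 5 | 46 |
| west | 1.00 | 7 | 34 |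
| west | 1.50 | 5 | 32 |
| west | 2.50 | 5 | 23 |
| south-west | 0.333 | 9 | 10 |
| south-west | 0.500 | 19 | 3 |
| south-west | 0.667 | 17 | 4 |
| south-west | 1.00 | 25 | 0 |
| south-west | 1.50 | 18 | 0 |
| south-west | 2.50 | 13 | 0 |
| south | 0.333 | 2 | 40 |
| south | 0.500 | 6 | 29 |
| south | 0.833 | 11 | 21 |
| south | 1.33 | 8 | 14 |
| south | 2.50 | 7 | 4 |

(each reading ± 2 percentage points)

- a species is counted by the E in it: one Z or X counts as two
- steps that have been proposed: E + J -> D; D -> G; E + D -> Z; E + D -> X; G -> Q

* the best time, 3.0 min at the latest, for G
* the amount of G, in percent of the E charged, at that time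

The charges fold into one number, the equivalents of J per E. Dividing the highest G reading by it gives 14.0% for west, 16.5% for south and 12.5% for south-west. These differ by at most 4 percentage points, while the scatter of a reading divided by the south equivalents is 3 points, so the readings do not clearly separate them. Their mean, read off scattered readings, is the peak yield per equivalent, 14.3%. With 1.00 equivalents, the flask should peak near 14.3%, and the highest readings, at 0.833 min to 1.00 min, put that peak near 1.00 min.

The forecast, “an envelope estimate, not a fit”, gave 13% (10% to 17%) at 0.9 min (0.65 min to 1.25 min), lower and earlier than the reckoning here.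

The flask gives 13.9% at 1.23 min.

    E + J → D (k = 6.10 L mol⁻¹ s⁻¹)
    D → G (k = 0.0140 s⁻¹)
    E + D → Z (k = 2.90 L mol⁻¹ s⁻¹)
    E + D → X (k = 1.40 L mol⁻¹ s⁻¹)
    G → Q (k = 0.0210 s⁻¹)

The neighbour charged with 17 mM of J has 1.70 equiv of J per E, so the same reckoning gives 24.3% of G. That neighbour reaches 19.5%, which is 11.5% per equivalent, less than the carried yield. Its highest G is more than the flask's 13.9%, by a factor of 1.40 on 1.70 times the J. At 3.0 min that neighbour holds 52.5% of the E charged as Q, 0% of its E, the limiting reagent, and 50.8% of its J.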